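**Total synthesis proposal for (1R,3S,4aR,5R,8aR)-5-[(3E)-4-carboxy-3-methylbut-3-en-1-yl]-3-hydroxy-1,4a-dimethyl-6-methylidenedecahydronaphthalene-1-carboxylic acid**

## Retrosynthetic overview

1. Endgame: the target comes from a C2 ketone (hydride from the open α face gives the axial alcohol), a C15 allylic alcohol (oxidised to the acid) and a C19 allyl ester.
2. Key disconnection: C8–C9 and C1–C10 are made in one gold-catalysed bicyclisation of an acyclic 1,6-enyne that carries a 2-methoxyallyl (enol ether) terminator. Ring B closes first, ring A second in the same operation; C17 appears as the exocyclic =CH2 and C2 as a ketone.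
3. Enabling feature: in ring B the exocyclic C8=C17 methylene sits next to C9, whose side chain is axial and anti-periplanar to the C10 methyl, and C2 (β to C10 through C1) carries oxygen. This is the pattern left by anti addition of an alkyne carbon (C8) and an enol carbon (C1) across a (Z)-C9=C10 olefin.
4. The enyne comes from a δ-lactone used as a temporary ring. Rhodium-catalysed asymmetric 1,4-addition of a (Z)-alkenyl boronate (C9–C16 and C20, from geraniol) to 5,6-dihydro-2H-pyran-2-one sets C5. Methylation and then 2-methoxyallylation (trans to the alkenyl group) set C4. Ring opening, mesylation and acetylide displacement give the butynyl arm.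

Key step: step 12

Assumption: the stereodescriptors of the SMILES are taken literally, i.e. trans-decalin, C4 carboxyl equatorial (anti to the C10 methyl), C2 hydroxyl axial, C9 side chain axial and anti to the C10 methyl; labdane numbering (C1–C20) is used for positions throughout.

## Route

Step 1
Reactants: 1 geraniol
Product: 2 tert-butyl{[(2E)-3,7-dimethylocta-2,6-dien-1-yl]oxy}dimethylsilane
Conditions: TBSCl, imidazole, CH2Cl2, rt
Reagents that add atoms: tert-butyldimethylsilyl chloride, CC(C)(C)[Si](C)(C)Cl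
Why: Standard silylation of a primary allylic alcohol (substitution at silicon), which gives a C15 protecting group without acidic C–H bonds for the later enolate steps.

Step 2
Reactants: 2 tert-butyl{[(2E)-3,7-dimethylocta-2,6-dien-1-yl]oxy}dimethylsilane
Product: 4 (4E)-6-[(tert-butyldimethylsilyl)oxy]-4-methylhex-4-enal, via epoxide 3 (not isolated)
Conditions: mCPBA (1.0 equiv), CH2Cl2, −20 °C; then H5IO6, THF/H2O, 0 °C
Reagents that add atoms: 3-chloroperoxybenzoic acid, O=C(OO)c1cccc(Cl)c1
Why: Prilezhaev epoxidation should take the more electron-rich remote olefin (the other one is deactivated by the allylic silyloxy group), and periodic acid cleaves the epoxide through its diol to the aldehyde and acetone without touching the E olefin.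

Step 3
Reactants: 4 (4E)-6-[(tert-butyldimethylsilyl)oxy]-4-methylhex-4-enal
Product: 5 tert-butyl{[(2E,6Z)-7-iodo-3-methylocta-2,6-dien-1-yl]oxy}dimethylsilane
Conditions: EtPPh3I, n-BuLi, THF, rt; I2, −78 °C; NaN(SiMe3)2, −20 °C; then 4, −78 °C → rt
Reagents that add atoms: ethyltriphenylphosphonium iodide, CC[P+](c1ccccc1)(c1ccccc1)c1ccccc1.[I-]; iodine, II
Why: Stork–Zhao olefination with the α-iodo ylide should give the (Z)-2-iodoalkene (iodine cis to the chain) under kinetic control, which is the geometry that later becomes the Z C9=C10 olefin.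

Step 4
Reactants: 5 tert-butyl{[(2E,6Z)-7-iodo-3-methylocta-2,6-dien-1-yl]oxy}dimethylsilane
Product: 6 tert-butyldimethyl{[(2E,6E)-3-methyl-7-(4,4,5,5-tetramethyl-1,3,2-dioxaborolan-2-yl)octa-2,6-dien-1-yl]oxy}silane
Conditions: B2pin2, PdCl2(PPh3)2 (3 mol %), PPh3, KOPh, toluene, 50 °C
Reagents that add atoms: bis(pinacolato)diboron, CC1(C)OB(OC1(C)C)B1OC(C)(C)C(C)(C)O1
Why: Miyaura borylation of an alkenyl iodide proceeds with retention of olefin geometry, so boron stays cis to the chain (the E descriptor only reflects the priority of CH3 over B).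

Step 5
Reactants: 6 tert-butyldimethyl{[(2E,6E)-3-methyl-7-(4,4,5,5-tetramethyl-1,3,2-dioxaborolan-2-yl)octa-2,6-dien-1-yl]oxy}silane; 7 5,6-dihydro-2H-pyran-2-one
Product: 8 (4S)-4-[(2Z,6E)-8-[(tert-butyldimethylsilyl)oxy]-6-methylocta-2,6-dien-2-yl]oxan-2-one
Conditions: [RhCl(C2H4)2]2 (2.5 mol %), (S)-BINAP (5.5 mol %), KOH (0.5 equiv), 1,4-dioxane/H2O 10:1, 50 °C; 7 (2 equiv); work-up at pH 3
Reagents that add atoms: none
Why: Hayashi–Miyaura asymmetric 1,4-addition (transmetalation to monovalent rhodium with retention of alkenyl geometry, enantioface-selective carbometalation, hydrolysis of the rhodium enolate) sets C5, and the (S)-BINAP complex is expected, by the model established for 2-cyclohexenone, to give the (S)-configured ring carbon.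

Step 6
Reactants: 8 (4S)-4-[(2Z,6E)-8-[(tert-butyldimethylsilyl)oxy]-6-methylocta-2,6-dien-2-yl]oxan-2-one
Product: 9 (3R,4S)-4-[(2Z,6E)-8-[(tert-butyldimethylsilyl)oxy]-6-methylocta-2,6-dien-2-yl]-3-methyloxan-2-one
Conditions: LiN(iPr)2, THF, −78 °C; MeI, −78 → −40 °C
Reagents that add atoms: iodomethane, CI
Why: Lactone enolate alkylation (SN2) should introduce the C4 methyl trans to the C5 alkenyl group, but this centre is planarised again in step 8, so only the constitution matters here.

Step 7
Reactants: 10 1-bromo-2,2-dimethoxypropane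
Product: 11 3-bromo-2-methoxyprop-1-ene
Conditions: iPr2NEt·TsOH (cat.), neat, 150 °C, MeOH distilled off
Reagents that add atoms: none
Why: Acid-catalysed loss of methanol from the ketal (ketal cracking) is the known preparation of this acetonyl equivalent, and any isomeric 1-bromo-2-methoxypropene is inert in step 8.

Step 8
Reactants: 9 (3R,4S)-4-[(2Z,6E)-8-[(tert-butyldimethylsilyl)oxy]-6-methylocta-2,6-dien-2-yl]-3-methyloxan-2-one; 11 3-bromo-2-methoxyprop-1-ene
Product: 12 (3R,4R)-4-[(2Z,6E)-8-[(tert-butyldimethylsilyl)oxy]-6-methylocta-2,6-dien-2-yl]-3-(2-methoxyprop-2-en-1-yl)-3-methyloxan-2-one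
Conditions: LiN(iPr)2, THF, −78 °C; DMPU; 11, −78 → −30 °C
Reagents that add atoms: none
Why: Alkylation of the tetrasubstituted lactone enolate by the allylic bromide should occur anti to the neighbouring C5 alkenyl group, so the entering C3 unit ends trans and the methyl cis to it, which sets the quaternary C4 with the relative configuration of the target (the C5 descriptor changes only because the priorities change).

Step 9
Reactants: 12 (3R,4R)-4-[(2Z,6E)-8-[(tert-butyldimethylsilyl)oxy]-6-methylocta-2,6-dien-2-yl]-3-(2-methoxyprop-2-en-1-yl)-3-methyloxan-2-one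
Product: 14 prop-2-en-1-yl (2R,3R,4Z,8E)-10-[(tert-butyldimethylsilyl)oxy]-3-(2-hydroxyethyl)-2-(2-methoxyprop-2-en-1-yl)-2,4,8-trimethyldeca-4,8-dienoate, via lithium carboxylate 13 (not isolated)
Conditions: LiOH·H2O, THF/MeOH/H2O, 40 °C; evaporate; allyl bromide, DMF, rt
Reagents that add atoms: lithium hydroxide, [Li+].[OH-]; allyl bromide, C=CCBr
Why: Saponification opens the temporary lactone ring and O-alkylation (SN2) of the carboxylate traps the open form as the allyl ester, while the enol ether and silyl ether are stable to base.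

Step 10
Reactants: 14 prop-2-en-1-yl (2R,3R,4Z,8E)-10-[(tert-butyldimethylsilyl)oxy]-3-(2-hydroxyethyl)-2-(2-methoxyprop-2-en-1-yl)-2,4,8-trimethyldeca-4,8-dienoate
Product: 15 prop-2-en-1-yl (2R,3R,4Z,8E)-10-[(tert-butyldimethylsilyl)oxy]-3-{2-[(methanesulfonyl)oxy]ethyl}-2-(2-methoxyprop-2-en-1-yl)-2,4,8-trimethyldeca-4,8-dienoate
Conditions: MsCl, Et3N, CH2Cl2, 0 °C
Reagents that add atoms: methanesulfonyl chloride, CS(=O)(=O)Cl
Why: Sulfonylation of the primary alcohol under basic conditions activates C7 and spares the acid-labile enol ether.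

Step 11
Reactants: 15 prop-2-en-1-yl (2R,3R,4Z,8E)-10-[(tert-butyldimethylsilyl)oxy]-3-{2-[(methanesulfonyl)oxy]ethyl}-2-(2-methoxyprop-2-en-1-yl)-2,4,8-trimethyldeca-4,8-dienoate
Product: 16 prop-2-en-1-yl (2R,3R)-3-[(2Z,6E)-8-[(tert-butyldimethylsilyl)oxy]-6-methylocta-2,6-dien-2-yl]-2-(2-methoxyprop-2-en-1-yl)-2-methylhept-6-ynoate
Conditions: LiC≡CH·H2NCH2CH2NH2, DMSO, rt
Reagents that add atoms: lithium acetylide ethylenediamine complex, [Li+].[C-]#C.NCCN
Why: SN2 displacement of the primary mesylate by acetylide in a dipolar aprotic solvent installs C8 and C17, and the allyl ester on the quaternary C4 is too hindered to be attacked at room temperature.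

Step 12
Reactants: 16 prop-2-en-1-yl (2R,3R)-3-[(2Z,6E)-8-[(tert-butyldimethylsilyl)oxy]-6-methylocta-2,6-dien-2-yl]-2-(2-methoxyprop-2-en-1-yl)-2-methylhept-6-ynoate
Product: 18 prop-2-en-1-yl (1R,4aR,5R,8aR)-5-[(3E)-5-hydroxy-3-methylpent-3-en-1-yl]-1,4a-dimethyl-6-methylidene-3-oxodecahydronaphthalene-1-carboxylate, via methyl enol ether 17 (not isolated)
Conditions: [Au{P(t-Bu)2(2-biphenylyl)}(NCMe)]SbF6 (3 mol %), 4 Å MS, CH2Cl2, −20 °C → rt; then AcOH/THF/H2O 3:1:1, 40 °C
Reagents that add atoms: water, O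
Why: Proposed new method: cationic monovalent gold activates the terminal alkyne, C9 of the (Z)-C9=C10 olefin attacks the internal alkyne carbon C8 (Markovnikov, cyclopropyl gold carbene with tertiary cation character at C10), the enol ether terminus C1 captures C10 anti to the new C8–C9 bond, and loss of a proton from the oxocarbenium ion followed by protodeauration gives enol ether 17 with the exocyclic C8=C17 methylene, which aqueous acetic acid hydrolyses to the C2 ketone while removing the silyl group. The closest known reactions are the gold-catalysed alkoxy- and carbocyclisations of 1,6-enynes whose internal olefin carbon is the more substituted one (six-membered ring with exocyclic methylene) and gold-catalysed enyne polycyclisations ended by carbon nucleophiles such as enol silanes; an enol ether placed on the allylic tether carbon so that it builds a quaternary ring-fusion carbon has not been shown. Ring B closes 6-exo-dig at the alkyne (6-endo-trig at the olefin) and ring A closes 6-endo-trig at the enol ether through a chair. C9 (R) and C10 (R) follow from stereospecific anti addition across the Z olefin, which leaves C11 and the C10 methyl anti (trans-diaxial) and C1 equatorial. The trans ring fusion is relayed from C5: allylic 1,3-strain with the cis C11 chain keeps H5 in the olefin plane, so the butynyl arm and the C4 arm lie on opposite faces as anti addition requires, while the cis-fused alternative would force the quaternary C4 against C11. The step needs six- over five-membered ring formation (secured by the tertiary C10 cation) and capture by the enol ether rather than by the C13=C14 olefin or an ester oxygen (secured by its much higher π-nucleophilicity and by the deactivating allylic silyloxy group).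

Step 13
Reactants: 18 prop-2-en-1-yl (1R,4aR,5R,8aR)-5-[(3E)-5-hydroxy-3-methylpent-3-en-1-yl]-1,4a-dimethyl-6-methylidene-3-oxodecahydronaphthalene-1-carboxylate
Product: 19 prop-2-en-1-yl (1R,3S,4aR,5R,8aR)-3-hydroxy-5-[(3E)-5-hydroxy-3-methylpent-3-en-1-yl]-1,4a-dimethyl-6-methylidenedecahydronaphthalene-1-carboxylate
Conditions: NaBH4, MeOH, 0 °C
Reagents that add atoms: none
Why: Hydride reduction of the C2 ketone should occur from the α face because the axial β trajectory is blocked by the two syn-axial methyl groups on C4 and C10, which gives the axial (S) alcohol, and the allyl ester is not reduced.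

Step 14
Reactants: 19 prop-2-en-1-yl (1R,3S,4aR,5R,8aR)-3-hydroxy-5-[(3E)-5-hydroxy-3-methylpent-3-en-1-yl]-1,4a-dimethyl-6-methylidenedecahydronaphthalene-1-carboxylate
Product: 21 prop-2-en-1-yl (1R,3S,4aR,5R,8aR)-5-[(3E)-4-carboxy-3-methylbut-3-en-1-yl]-3-hydroxy-1,4a-dimethyl-6-methylidenedecahydronaphthalene-1-carboxylate, via enal 20 (not isolated)
Conditions: MnO2, CH2Cl2, rt; filter; then NaClO2, NaH2PO4, 2-methyl-2-butene, t-BuOH/H2O, rt
Reagents that add atoms: sodium chlorite, [Na+].[O-]Cl=O
Why: MnO2 oxidises only the allylic alcohol (the hindered saturated C2 alcohol is inert) and the Pinnick oxidation converts the enal into the acid with retention of the E geometry while the scavenger protects the olefins from hypochlorite.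

Step 15
Reactants: 21 prop-2-en-1-yl (1R,3S,4aR,5R,8aR)-5-[(3E)-4-carboxy-3-methylbut-3-en-1-yl]-3-hydroxy-1,4a-dimethyl-6-methylidenedecahydronaphthalene-1-carboxylate
Product: 22 (1R,3S,4aR,5R,8aR)-5-[(3E)-4-carboxy-3-methylbut-3-en-1-yl]-3-hydroxy-1,4a-dimethyl-6-methylidenedecahydronaphthalene-1-carboxylic acid
Conditions: Pd(PPh3)4 (5 mol %), morpholine, THF, rt; then 1 M HCl work-up
Reagents that add atoms: none
Why: Tsuji–Trost deallylation (zerovalent palladium ionises the allyl ester to a π-allyl complex that morpholine captures) frees the hindered C4 carboxylic acid under neutral conditions without touching a stereocentre.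

## Compound list

1 | geraniol, (2E)-3,7-dimethylocta-2,6-dien-1-ol | CC(C)=CCC/C(C)=C/CO | starting material
2 | tert-butyl{[(2E)-3,7-dimethylocta-2,6-dien-1-yl]oxy}dimethylsilane | CC(C)=CCC/C(C)=C/CO[Si](C)(C)C(C)(C)C | intermediate
3 | tert-butyl{[(2E)-5-(3,3-dimethyloxiran-2-yl)-3-methylpent-2-en-1-yl]oxy}dimethylsilane (racemic epoxide, not isolated) | CC1(C)OC1CC/C(C)=C/CO[Si](C)(C)C(C)(C)C | intermediate
4 | (4E)-6-[(tert-butyldimethylsilyl)oxy]-4-methylhex-4-enal | O=CCC/C(C)=C/CO[Si](C)(C)C(C)(C)C | intermediate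
5 | tert-butyl{[(2E,6Z)-7-iodo-3-methylocta-2,6-dien-1-yl]oxy}dimethylsilane | I/C(C)=C\CC/C(C)=C/CO[Si](C)(C)C(C)(C)C | intermediate
6 | tert-butyldimethyl{[(2E,6E)-3-methyl-7-(4,4,5,5-tetramethyl-1,3,2-dioxaborolan-2-yl)octa-2,6-dien-1-yl]oxy}silane (boron cis to the chain) | CC1(C)OB(OC1(C)C)/C(C)=C\CC/C(C)=C/CO[Si](C)(C)C(C)(C)C | intermediate
7 | 5,6-dihydro-2H-pyran-2-one | O=C1C=CCCO1 | starting material
8 | (4S)-4-[(2Z,6E)-8-[(tert-butyldimethylsilyl)oxy]-6-methylocta-2,6-dien-2-yl]oxan-2-one | O=C1C[C@H](CCO1)/C(C)=C\CC/C(C)=C/CO[Si](C)(C)C(C)(C)C | intermediate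
9 | (3R,4S)-4-[(2Z,6E)-8-[(tert-butyldimethylsilyl)oxy]-6-methylocta-2,6-dien-2-yl]-3-methyloxan-2-one | C[C@H]1C(=O)OCC[C@@H]1/C(C)=C\CC/C(C)=C/CO[Si](C)(C)C(C)(C)C | intermediate
10 | 1-bromo-2,2-dimethoxypropane | COC(C)(CBr)OC | starting material
11 | 3-bromo-2-methoxyprop-1-ene (2-methoxyallyl bromide) | COC(=C)CBr | intermediate
12 | (3R,4R)-4-[(2Z,6E)-8-[(tert-butyldimethylsilyl)oxy]-6-methylocta-2,6-dien-2-yl]-3-(2-methoxyprop-2-en-1-yl)-3-methyloxan-2-one | COC(=C)C[C@@]1(C)C(=O)OCC[C@@H]1/C(C)=C\CC/C(C)=C/CO[Si](C)(C)C(C)(C)C | intermediate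
13 | lithium (2R,3R,4Z,8E)-10-[(tert-butyldimethylsilyl)oxy]-3-(2-hydroxyethyl)-2-(2-methoxyprop-2-en-1-yl)-2,4,8-trimethyldeca-4,8-dienoate (not isolated) | [Li+].COC(=C)C[C@@](C)(C(=O)[O-])[C@H](CCO)/C(C)=C\CC/C(C)=C/CO[Si](C)(C)C(C)(C)C | intermediate
14 | prop-2-en-1-yl (2R,3R,4Z,8E)-10-[(tert-butyldimethylsilyl)oxy]-3-(2-hydroxyethyl)-2-(2-methoxyprop-2-en-1-yl)-2,4,8-trimethyldeca-4,8-dienoate | COC(=C)C[C@@](C)(C(=O)OCC=C)[C@H](CCO)/C(C)=C\CC/C(C)=C/CO[Si](C)(C)C(C)(C)C | intermediate
15 | prop-2-en-1-yl (2R,3R,4Z,8E)-10-[(tert-butyldimethylsilyl)oxy]-3-{2-[(methanesulfonyl)oxy]ethyl}-2-(2-methoxyprop-2-en-1-yl)-2,4,8-trimethyldeca-4,8-dienoate | COC(=C)C[C@@](C)(C(=O)OCC=C)[C@H](CCOS(C)(=O)=O)/C(C)=C\CC/C(C)=C/CO[Si](C)(C)C(C)(C)C | intermediate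
16 | prop-2-en-1-yl (2R,3R)-3-[(2Z,6E)-8-[(tert-butyldimethylsilyl)oxy]-6-methylocta-2,6-dien-2-yl]-2-(2-methoxyprop-2-en-1-yl)-2-methylhept-6-ynoate | COC(=C)C[C@@](C)(C(=O)OCC=C)[C@H](CCC#C)/C(C)=C\CC/C(C)=C/CO[Si](C)(C)C(C)(C)C | intermediate
17 | cyclised methyl enol ether: the C2 methyl enol ether (C2=C3) of ketone 18 with the C15 tert-butyldimethylsilyl ether still in place, ring stereocentres as in 18 (not isolated) | C=C1CC[C@@H]2[C@](C)(CC(OC)=C[C@@]2(C)C(=O)OCC=C)[C@@H]1CC/C(C)=C/CO[Si](C)(C)C(C)(C)C | intermediate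
18 | prop-2-en-1-yl (1R,4aR,5R,8aR)-5-[(3E)-5-hydroxy-3-methylpent-3-en-1-yl]-1,4a-dimethyl-6-methylidene-3-oxodecahydronaphthalene-1-carboxylate | C=C1CC[C@@H]2[C@](C)(CC(=O)C[C@@]2(C)C(=O)OCC=C)[C@@H]1CC/C(C)=C/CO | intermediate
19 | prop-2-en-1-yl (1R,3S,4aR,5R,8aR)-3-hydroxy-5-[(3E)-5-hydroxy-3-methylpent-3-en-1-yl]-1,4a-dimethyl-6-methylidenedecahydronaphthalene-1-carboxylate | C=C1CC[C@@H]2[C@](C)(C[C@H](O)C[C@@]2(C)C(=O)OCC=C)[C@@H]1CC/C(C)=C/CO | intermediate
20 | prop-2-en-1-yl (1R,3S,4aR,5R,8aR)-3-hydroxy-1,4a-dimethyl-6-methylidene-5-[(3E)-3-methyl-5-oxopent-3-en-1-yl]decahydronaphthalene-1-carboxylate (not isolated) | C=C1CC[C@@H]2[C@](C)(C[C@H](O)C[C@@]2(C)C(=O)OCC=C)[C@@H]1CC/C(C)=C/C=O | intermediate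
21 | prop-2-en-1-yl (1R,3S,4aR,5R,8aR)-5-[(3E)-4-carboxy-3-methylbut-3-en-1-yl]-3-hydroxy-1,4a-dimethyl-6-methylidenedecahydronaphthalene-1-carboxylate | C=C1CC[C@@H]2[C@](C)(C[C@H](O)C[C@@]2(C)C(=O)OCC=C)[C@@H]1CC/C(C)=C/C(=O)O | intermediate
22 | (1R,3S,4aR,5R,8aR)-5-[(3E)-4-carboxy-3-methylbut-3-en-1-yl]-3-hydroxy-1,4a-dimethyl-6-methylidenedecahydronaphthalene-1-carboxylic acid | C=C1CC[C@@H]2[C@](C)(C[C@H](O)C[C@@]2(C)C(=O)O)[C@@H]1CC/C(C)=C/C(=O)O | target

## Step count and risks

Total step count: 15. Longest linear sequence: 14 steps (steps 1–6 and 8–15; step 7 prepares the alkylating agent).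

Steps most likely to fail:

1. Step 12 (proposed new method). The C10 cation may be quenched by proton loss or by the C13=C14 olefin before the enol ether closes ring A, or the enol ether may be hydrolysed by traces of acid before the cyclisation starts. The fallback uses known chemistry in separate operations; it sets out from 16 and comes back at 18. Mild hydrolysis of the enol ether (oxalic acid on wet silica gel) would give the methyl ketone F1. The same gold complex, [Au{P(t-Bu)2(2-biphenylyl)}(NCMe)]SbF6, in CH2Cl2/MeOH would effect the established methoxycyclisation of the 1,6-enyne to the ring B tertiary methyl ether F2 (exocyclic methylene, C9 set as in the main route). LiN(iPr)2/Me3SiCl would give the terminal trimethylsilyl enol ether F3. TiCl4 at −78 °C would ionise the tertiary ether and close ring A by intramolecular tert-alkylation of the enol silane to the silyl-protected ketone F4. In this closure the ring fusion is not tied to an anti addition, so a cis-fused isomer may have to be separated. AcOH/THF/H2O would then convert F4 into 18.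

2. Step 5. Transmetalation of the α-branched alkenyl boronate may be slow, so that protodeboronation and hydrolysis of the lactone under the basic aqueous conditions lower the conversion or the enantioselectivity. The fallback replaces catalyst control by an oxazolidinone auxiliary; it sets out from 5 and comes back at 8. Iodide 5 would be converted by t-BuLi (Et2O, −78 °C), MgBr2·OEt2 and CuBr·SMe2 into the alkenyl copper–magnesium reagent. This would be added to the N-enoyl oxazolidinone acceptor F5 (made from 4-benzyl-1,3-oxazolidin-2-one, as the enantiomer that furnishes the (S) configuration at C5, and (2E)-5-[(4-methoxybenzyl)oxy]pent-2-enoic acid) to give the 1,4-adduct F6, with the face chosen by the chelated s-cis conformer of the auxiliary. DDQ would remove the 4-methoxybenzyl group to give the hydroxy imide F7, and DBU would close the lactone with release of the auxiliary, giving 8.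

3. Step 8. The hindered tertiary enolate may react slowly, so that decomposition of the labile bromo enol ether and O-alkylation compete. The fallback installs the carbon skeleton with a robust electrophile and adjusts the oxidation state afterwards; it sets out from 9 and comes back at 12. Alkylation of the enolate of 9 with allyl bromide (same facial preference) would give the allyl lactone F8. Wacker oxidation (PdCl2, CuCl, O2, DMF/H2O) of the terminal olefin would give the methyl ketone F9. MeOSiMe3 with catalytic Me3SiOTf would give the dimethyl ketal F10, and Me3SiOTf/iPr2NEt would eliminate methanol towards the methyl group to give 12.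

## Further compounds

F1 | step 12 | prop-2-en-1-yl (2R,3R)-3-[(2Z,6E)-8-[(tert-butyldimethylsilyl)oxy]-6-methylocta-2,6-dien-2-yl]-2-methyl-2-(2-oxopropyl)hept-6-ynoate | CC(=O)C[C@@](C)(C(=O)OCC=C)[C@H](CCC#C)/C(C)=C\CC/C(C)=C/CO[Si](C)(C)C(C)(C)C
F2 | step 12 | ring B tertiary methyl ether: monocyclic product with C8=CH2, methoxy on C10 in place of the C1–C10 bond, C4, C5 and C9 as in 18, methyl ketone arm and silyl ether retained | C=C1CC[C@@H]([C@](C)(C(=O)OCC=C)CC(C)=O)[C@](C)(OC)[C@@H]1CC/C(C)=C/CO[Si](C)(C)C(C)(C)C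
F3 | step 12 | terminal trimethylsilyl enol ether of F2 | C=C1CC[C@@H]([C@](C)(C(=O)OCC=C)CC(=C)O[Si](C)(C)C)[C@](C)(OC)[C@@H]1CC/C(C)=C/CO[Si](C)(C)C(C)(C)C
F4 | step 12 | tert-butyldimethylsilyl ether of 18 | C=C1CC[C@@H]2[C@](C)(CC(=O)C[C@@]2(C)C(=O)OCC=C)[C@@H]1CC/C(C)=C/CO[Si](C)(C)C(C)(C)C
F5 | step 5 | 4-benzyl-3-{(2E)-5-[(4-methoxybenzyl)oxy]pent-2-enoyl}-1,3-oxazolidin-2-one (hand of the auxiliary not drawn in F5–F7) | O=C1OCC(Cc2ccccc2)N1C(=O)/C=C/CCOCc3ccc(OC)cc3
F6 | step 5 | 1,4-adduct: N-acyl oxazolidinone carrying the (Z)-alkenyl group at C5 and the 4-methoxybenzyl ether on C7 | O=C1OCC(Cc2ccccc2)N1C(=O)C[C@H](CCOCc3ccc(OC)cc3)/C(C)=C\CC/C(C)=C/CO[Si](C)(C)C(C)(C)C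
F7 | step 5 | hydroxy imide obtained from F6 by removal of the 4-methoxybenzyl group | O=C1OCC(Cc2ccccc2)N1C(=O)C[C@H](CCO)/C(C)=C\CC/C(C)=C/CO[Si](C)(C)C(C)(C)C
F8 | step 8 | 3-allyl analogue of 12: allyl in place of 2-methoxyallyl, same configuration | C=CC[C@@]1(C)C(=O)OCC[C@@H]1/C(C)=C\CC/C(C)=C/CO[Si](C)(C)C(C)(C)C
F9 | step 8 | 3-(2-oxopropyl) analogue of 12 | CC(=O)C[C@@]1(C)C(=O)OCC[C@@H]1/C(C)=C\CC/C(C)=C/CO[Si](C)(C)C(C)(C)C
F10 | step 8 | 3-(2,2-dimethoxypropyl) analogue of 12 | COC(C)(OC)C[C@@]1(C)C(=O)OCC[C@@H]1/C(C)=C\CC/C(C)=C/CO[Si](C)(C)C(C)(C)C
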